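Left-handed product is best counted per partner charged: Y is the highest left-handed product over the partner charge, partner being the limiting reagent (0.800 mM against 2.00 mM of both substrates in the flask).

| flask | left-handed substrate | right-handed substrate | partner | remark | time |
|---|---|---|---|---|---|
| Thursday's | 0.67 mM | 0.67 mM | 0.80 mM | run made earlier |  |
| Friday's | 1.5 mM | 1.5 mM | 0.80 mM | run made earlier |  |
| flask | 1.0 mM | 1.0 mM | 0.800 mM |  | 8.0 min |

- Thursday's (time / min: left-handed product / %): 0.417: 11.4; 0.833: 16.5; 1.33: 18.5; 2.50: 19.0; 5.00: 18.2
- Friday's (time / min: left-handed product / %): 0.417: 9.3; 0.833: 11.3; 1.33: 12.2; 2.50: 12.0; 5.00: 10.3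

(scatter of a reading: 0.5 percentage points)

- the moment within 8.0 min at which there is most left-handed product
- the amount of left-handed product, in percent of the left-handed substrate and right-handed substrate together charged, at that time

- partner is single-handed; left-handed substrate and right-handed substrate are mirror images of each other, charged as a racemate, each of them at the stated concentration
- the handed part of partner does not stay in what it makes, so the products of the two hands are mirror images too

Read from the peaks, Y is 0.318 on Thursday and 0.457 on Friday. This 1.44-fold rise in Y is smaller than the 2.24-fold rise in c, the charge of each hand. Supposing partner is shared between capture proportional to c and a loss independent of c, the reciprocal of Y equals a + b/c, and the two runs give a = 1.41 and b = 1.16 mM. For the flask, Y = 0.389, which is 15.6% of the substrates charged. The highest readings, at 2.50 min and 1.33 min, put the peak near their geometric mean, 1.82 min.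

The forecast gives 15.3% at 1.7 min: "I interpolate empirically". The flask gives 15.5% at 1.69 min.

    partner + left-handed substrate → left-handed product (k = 19.0 L mol⁻¹ s⁻¹)
    partner + right-handed substrate → right-handed product (k = 8.00 L mol⁻¹ s⁻¹)
    partner → decomposed reagent (k = 0.0120 s⁻¹)
    left-handed product ⇌ right-handed product (k = 0.00310 s⁻¹)

The result makes Y in this flask 0.386. Partner's half-life by decomposition alone, 0.96 min, is shorter than its half-life by capture with right-handed substrate at 0.292 min, 1.6 min, and this flask holds 0.266 mM of decomposed reagent at 1.70 min. Carried at the same c to the neighbour with 1.4 mM of partner, the Y reckoned for the flask promises 27.2%; that neighbour gives 24.8%, a Y of 0.354.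

The numbers in the tables are simulated for substances that don't exist, noise included.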